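## Retrosynthetic overview
1. Target 6 ⇒ phenol 4 by disconnecting the quinone C4–O bond. This is the key step: para C–H oxygenation of a 2-methoxy-6-alkylphenol by oxygen-atom transfer from anodically generated phthalimide-N-oxyl (new).
2. Phenol 4 ⇒ o-eugenol 1 + erucic acid 2. The C13=C14 double bond of erucic acid sits exactly 12 carbons from CO2H, so cross-metathesis with the allyl group, then hydrogenation in the same pot, gives the full C15 chain.
3. No ring is built. The only ring is the benzene ring of 1, carried through and converted to the quinone in the last step.

Assumption: the target has no stereocentre and no stereogenic double bond, so it is achiral and there is no enantiomer to control; the E/Z mixture of 3 is erased by hydrogenation.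

## Route

Step 1
Reactants: 1 2-allyl-6-methoxyphenol (o-eugenol, 3.0 equiv); 2 erucic acid, (Z)-docos-13-enoic acid (1.0 equiv, ≥98 %)
Product: 4 15-(2-hydroxy-3-methoxyphenyl)pentadecanoic acid, via alkenoic acid 3 (not isolated)
Conditions: (i) Hoveyda–Grubbs II (2 mol %), 1,4-benzoquinone (10 mol %), EtOAc, 50 °C, N2 stream; (ii) same pot: 10 % Pd/C, H2 (3 bar), 25 °C; chromatography, then crystallisation
Reagents that add atoms: none
Why: Olefin cross-metathesis of the terminal allyl arene with the internal C13=C14 olefin of 2 attaches the chain (free phenol and acid are tolerated; benzoquinone and the acid suppress Ru–H double-bond migration), and heterogeneous catalytic hydrogenation then removes the E/Z mixture and turns the co-formed 1-decene into decane; no stereocentre is formed.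

Step 2
Reactants: 4 15-(2-hydroxy-3-methoxyphenyl)pentadecanoic acid
Product: 6 15-(5-methoxy-3,6-dioxocyclohexa-1,4-dien-1-yl)pentadecanoic acid, via phthalimidooxy dienone 5 (not isolated)
Conditions: N-hydroxyphthalimide (2.0 equiv), 2,6-lutidine (3.0 equiv), n-Bu4NBF4 (0.1 M), MeCN/CH2Cl2 4:1, divided cell, RVC anode, Pt cathode (AcOH in the catholyte), 5 mA cm−2, 2.5 F mol−1, 20 °C
Reagents that add atoms: N-hydroxyphthalimide (NHPI), O=C1c2ccccc2C(=O)N1O
Why: Proposed new method: anodic oxidation of NHPI/lutidine (about 0.9 V vs SCE, at or below the potential of phenol 4) gives phthalimide-N-oxyl (PINO); PINO abstracts the phenolic H of 4 (O–H BDE about 83 against 88 kcal/mol for NHPI, and phenols react more than 10^3 times faster than any C–H of the chain), which returns NHPI; the phenoxyl radical, present at far lower concentration than the longer-lived PINO, cross-couples with a second PINO at C4, its only unsubstituted carbon of high spin density (adducts at the substituted C2 and C6 cannot eliminate and revert), forming the C4–O bond in dienone 5; lutidine then removes the doubly allylic C4–H and the weak N–O bond breaks with loss of phthalimide (Kornblum–DeLaMare-type elimination) to give the quinone; the closest known reaction type is the Teuber oxidation with Fremy's salt, which follows the same H-abstraction, radical-coupling and elimination sequence with •ON(SO3K)2, together with NHPI-mediated anodic C–H oxidations, but NHPI has not been shown to act as the oxygen-atom donor to a phenol para carbon; C4 of 5 is transient and racemic, and no stereocentre remains.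

## Compound list
1 | 2-allyl-6-methoxyphenol (o-eugenol) | COc1cccc(CC=C)c1O | starting material
2 | erucic acid, (Z)-docos-13-enoic acid | CCCCCCCC/C=C\CCCCCCCCCCCC(=O)O | starting material
3 | 15-(2-hydroxy-3-methoxyphenyl)pentadec-13-enoic acid, E/Z mixture (E drawn) | COc1cccc(C/C=C/CCCCCCCCCCCC(=O)O)c1O | intermediate (not isolated)
4 | 15-(2-hydroxy-3-methoxyphenyl)pentadecanoic acid | COc1cccc(CCCCCCCCCCCCCCC(=O)O)c1O | intermediate
5 | 15-{3-[(1,3-dioxoisoindolin-2-yl)oxy]-5-methoxy-6-oxocyclohexa-1,4-dien-1-yl}pentadecanoic acid, racemic at ring C3 | COC1=CC(ON2C(=O)c3ccccc3C2=O)C=C(CCCCCCCCCCCCCCC(=O)O)C1=O | intermediate (not isolated)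
6 | 15-(5-methoxy-3,6-dioxocyclohexa-1,4-dien-1-yl)pentadecanoic acid | COC1=CC(=O)C=C(CCCCCCCCCCCCCCC(=O)O)C1=O | target

## Step count and risks
Total step count: 2. Longest linear sequence: 2 steps.

The route has only two steps, so both are given, the more risky first.

1. Step 2 (the proposed new reaction). The risks are phenoxyl–phenoxyl coupling to a diphenoquinone, slow fragmentation if 5 first tautomerises to the N-aryloxyphthalimide, and PINO attack on the CH2 next to the quinone at high conversion. The fallback uses known chemistry and sets out from 4. It is the Teuber oxidation with potassium nitrosodisulfonate (Fremy's salt, 2.5 equiv) in KH2PO4-buffered water/CH2Cl2 with Aliquat 336 at 20 °C, the established method for 2-methoxy-6-alkyl-1,4-benzoquinones. It comes back to the route at 6 and makes no new compound (F0).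

2. Step 1. The coupling is statistical: with 3 equiv of 1 about 60 % of 2 can end up in 3. Ru–H double-bond migration would give chain homologues that cannot be separated later, and other monoenoic acids in technical erucic acid would do the same, hence the ≥98 % grade. The fallback sets out from 2. Self-metathesis of 2 (Grubbs II, neat, 45 °C) gives the symmetrical (E)-hexacos-13-enedioic acid F1, which is purified by crystallisation. Cross-metathesis of F1 with 1 (4 equiv, Hoveyda–Grubbs II, benzoquinone, EtOAc, 50 °C) then gives 3 from both halves of the diacid, with no unwanted alkyl fragment. Here 3 is isolated, and the fallback comes back to the route at 3, which is hydrogenated (Pd/C, H2) to 4 as in step 1.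

Further compounds
F1 | step 1 | (E)-hexacos-13-enedioic acid | OC(=O)CCCCCCCCCCC/C=C/CCCCCCCCCCCC(=O)O
F0 | step 2 | none | none
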